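The runs were generated by integration for substances that don't exist.

The mono adduct was what this flask was for, yet in the noon run it read 3.7% at 10.0 h, with the solid down to 62.5%.

| setting | noon | summer | flask |
|---|---|---|---|
| solid substrate | 0.050 M | 0.050 M | 0.050 M |
| partner | 1 equiv | 1.5 equiv | 2.00 equiv |
| remark | run made earlier | run made earlier |  |
| time |  |  | 15 h |

- noon (time / h: solid substrate / %, mono adduct / %): 0.500: 97.3, 0.3; 1.33: 94.4, 0.6; 2.50: 89.6, 0.1; 4.00: 82.9, 0.8; 5.00: 80.2, 0.6; 8.00: 68.3, 3.8; 10.0: 62.5, 3.7
- summer (time / h: solid substrate / %, mono adduct / %): 0.667: 96.6, 0.4; 1.00: 94.3, 0; 1.50: 92.8, 0.5; 2.50: 89.9, 0.3; 4.00: 82.2, 1.6; 6.00: 74.7, 3.5; 10.0: 61.4, 7.3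

(readings scatter by 0.5 percentage points)

- at the start none of the solid substrate is in solution

- how much solid substrate there is at 15 h, in percent of the solid substrate charged (only what is still solid)
- how much mono adduct there is at 15 h, in percent of the solid substrate charged
- how much double product there is at 15 h, in percent of the solid substrate charged
- how much triple product there is at 15 h, in percent of the solid substrate charged

My note for whoever took over the bench:

1. In the flask: the solid substrate is the limiting reagent, against 2.00 equiv of partner. Its balance in the noon run at 10.0 h left 33.8% that was neither solid nor mono adduct, and I took this for substrate in solution.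

2. I used J, the concentration leaving the solid per hour, which is the charge times the fraction gone, divided by the time. The noon run gave 1.88 mM/h, and the summer run 1.93 mM/h.

3. Leave the partner as charged: going from 1 equiv to 1.5 equiv moved the solid at 10.0 h by 1.1 percentage points, against a scatter of 0.5 points.

4. When you came, at 15 h, I expected 43.8% solid, holding J constant.

5. The forecast, higher than mine on the solid, gave 47.5% solid, 14% mono adduct, 3.5% double product and 0.5% triple product, on the ground that “its loss is dissolution-controlled and independent of partner”.

The flask gave 45.9% solid, 15.2% mono adduct, 0.161% double product and 0.131% triple product, and the forecast stood within tolerance.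

    starting material + partner → mono adduct (k = 0.545 /M/h)
    partner + mono adduct → double product (k = 0.0449 /M/h)
    partner + double product → triple product (k = 2.52 /M/h)
    partner + triple product → tetra adduct (k = 0.595 /M/h)
    crystals ⇌ tetra adduct, rate k5*(cs5 - [tetra adduct]) while solid is left; crystals form when [tetra adduct] > cs5 (solubility = 16.0 mM, k = 1.60 /h)
    2 partner → homo dimer (k = 0.0936 /M/h)
    solid substrate ⇌ starting material, rate k7*(cs7 - [starting material]) while solid is left; crystals form when [starting material] > cs7 (solubility = 49.0 mM, k = 0.0483 /h)

In this flask, the solid lost 1.80 mM/h on average over 15 h, and at that time 38.6% stood as starting material. The neighbour was charged with 0.12 M of solid substrate, with the same equivalents and the same time. Reckoned with the same J, 15 h takes 23.5% of that charge, which leaves 76.5% solid. The neighbour held, at the same time, 76.3% solid.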